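The route rests on disconnecting the three phenolic C2–O bonds, one on each ring, and not any bond of the depside skeleton. In rings A, B and C alike the hydroxyl sits on C2, ortho to the ring's own carboxyl carbon on C1, while C6 carries a methyl group, so each carbonyl oxygen has exactly one ortho C–H within reach. A single carbonyl-directed C–H oxygenation catalysed by [RuCl2(p-cymene)]2 should therefore install all three hydroxyls at once. Its precursor is the hydroxyl-free tridepside built from 3,4-dimethoxy-2-methylbenzoic acid and two 4-hydroxy-2-methylbenzoate units, with the ring C carboxyl held as a 4-nitrobenzyl ester.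

Key step: step 7

Remarks on the chemistry (assumptions):
- Numbering: in every ring C1 carries the carboxyl carbon, C2 the hydroxyl of the target (a C–H in the precursor) and C6 the methyl group. Ring A is the dimethoxy ring (OMe on C4 and C5), ring B the middle ring, ring C the ring bearing the free acid. The target has no stereocentre.
- The ring C carboxyl is carried through the oxidation as a 4-nitrobenzyl ester, not as the free acid. A free acid would become a mixed trifluoroacetic anhydride in the TFA/TFAA medium, which is an acylating agent and a poorer directing group. An alkyl ester makes ring C the best-precedented of the three directing situations. The nitro-deactivated benzyl group should resist hot acid, persulfate and metalation, and leaves by neutral hydrogenolysis. The skeleton and the three bonds formed are unchanged.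
- Bromination of 1 is assumed to occur para to the 3-methoxy group, because the 2-methoxy group is twisted out of conjugation by its two neighbours.

Step 1
Reactants: 1 2,3-dimethoxytoluene
Product: 2 1-bromo-3,4-dimethoxy-2-methylbenzene
Conditions: NBS (1.05 equiv), MeCN, 0 °C to rt
Reagents that add atoms: N-bromosuccinimide, O=C1CCC(=O)N1Br
Why: Electrophilic aromatic bromination should go para to the only freely conjugating methoxy group (the 3-OMe), which places bromine on the carbon next to the methyl group.

Step 2
Reactants: 2 1-bromo-3,4-dimethoxy-2-methylbenzene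
Product: 4 3,4-dimethoxy-2-methylbenzoic acid, via aryllithium 3 (not isolated)
Conditions: n-BuLi (1.1 equiv), THF, −78 °C; CO2 (g), −78 °C to rt; 1 M HCl
Reagents that add atoms: carbon dioxide, O=C=O
Why: Bromine–lithium exchange followed by carboxylation of the aryllithium is a standard benzoic acid synthesis and fixes the carboxyl carbon exactly where bromine stood.

Step 3
Reactants: 5 4-hydroxy-2-methylbenzoic acid
Product: 6 4-nitrobenzyl 4-hydroxy-2-methylbenzoate
Conditions: 4-nitrobenzyl bromide (1.05 equiv), KHCO3 (1.2 equiv), DMF, 40 °C
Reagents that add atoms: 4-nitrobenzyl bromide, O=[N+]([O-])c1ccc(CBr)cc1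
Why: SN2 alkylation of the carboxylate should be selective because KHCO3 ionises the acid but not the phenol, so the 4-hydroxyl stays free.

Step 4
Reactants: 4 3,4-dimethoxy-2-methylbenzoic acid; 6 4-nitrobenzyl 4-hydroxy-2-methylbenzoate
Product: 7 4-nitrobenzyl 4-[(3,4-dimethoxy-2-methylbenzoyl)oxy]-2-methylbenzoate
Conditions: DCC (1.2 equiv), DMAP (0.1 equiv), CH2Cl2, 0 °C to rt
Reagents that add atoms: none
Why: Steglich esterification of a benzoic acid with only one ortho substituent and an unhindered phenol should form the aryl ester readily.

Step 5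
Reactants: 7 4-nitrobenzyl 4-[(3,4-dimethoxy-2-methylbenzoyl)oxy]-2-methylbenzoate
Product: 8 4-[(3,4-dimethoxy-2-methylbenzoyl)oxy]-2-methylbenzoic acid
Conditions: H2 (1 atm), 10% Pd/C, EtOAc–THF, rt; dilute aq. HCl wash
Reagents that add atoms: none
Why: Catalytic hydrogenolysis of a 4-nitrobenzyl ester (nitro reduction and benzylic C–O cleavage) should free the acid under neutral conditions that leave the aryl ester and the methoxy groups untouched.

Step 6
Reactants: 8 4-[(3,4-dimethoxy-2-methylbenzoyl)oxy]-2-methylbenzoic acid; 6 4-nitrobenzyl 4-hydroxy-2-methylbenzoate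
Product: 9 4-nitrobenzyl 4-({4-[(3,4-dimethoxy-2-methylbenzoyl)oxy]-2-methylbenzoyl}oxy)-2-methylbenzoate
Conditions: DCC (1.2 equiv), DMAP (0.1 equiv), CH2Cl2, 0 °C to rt
Reagents that add atoms: none
Why: A second Steglich esterification, again with a mono-ortho-substituted acid, should give the hydroxyl-free tridepside ester, since no phenol needs protection.

Step 7
Reactants: 9 4-nitrobenzyl 4-({4-[(3,4-dimethoxy-2-methylbenzoyl)oxy]-2-methylbenzoyl}oxy)-2-methylbenzoate
Product: 11 4-nitrobenzyl 2-hydroxy-4-({2-hydroxy-4-[(2-hydroxy-4,5-dimethoxy-6-methylbenzoyl)oxy]-6-methylbenzoyl}oxy)-6-methylbenzoate, via tris(trifluoroacetate) 10 (not isolated)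
Conditions: [RuCl2(p-cymene)]2 (10 mol %), K2S2O8 (4.5 equiv, in portions), TFA/TFAA (4:1), 80 °C; then THF/aq. NaH2PO4–Na2HPO4 (pH 7), rt
Reagents that add atoms: trifluoroacetic acid, OC(=O)C(F)(F)F; trifluoroacetic anhydride, O=C(OC(=O)C(F)(F)F)C(F)(F)F (the shared trifluoroacetate pool supplies the three phenolic oxygen atoms)
Why: Proposed new method: each ester carbonyl oxygen should bind a cationic divalent ruthenium trifluoroacetate, carboxylate-assisted concerted metalation–deprotonation at the only free ortho C–H (C2 of rings A, B and C) should give a five-membered ruthenacycle, persulfate should oxidise it to a tetravalent ruthenium trifluoroacetate, and C–O reductive elimination should release an aryl trifluoroacetate and divalent ruthenium, the cycle running once per ring before the three trifluoroacetates of 10 are hydrolysed in the buffered work-up. The closest known reaction type is the ester-directed ortho-C–H hydroxylation of simple alkyl benzoates under ruthenium catalysis with persulfate in TFA/TFAA; unproven are direction by the two less basic aryl ester carbonyls, three events on one substrate and survival of the dimethoxy ring A. No ring is closed and no stereocentre is formed. Site selectivity is needed for C2 over C3 and C5 of rings B and C and over C3 of ring A: the C6 methyl groups block the second ortho position of every carbonyl, metalation on the O-aryl side would need a six-membered chelate and is disfavoured, and the acyl group deactivates ring A towards undirected attack. Each new oxygen stays masked as an electron-poor trifluoroacetate until work-up, which matters most on ring A, where the oxygen on C2 lies para to the C5 methoxy group and a free phenol would invite quinone formation. The 4-nitrobenzyl ester keeps the ring C carboxyl from forming a mixed anhydride and gives that ring an alkyl ester director.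

Step 8
Reactants: 11 4-nitrobenzyl 2-hydroxy-4-({2-hydroxy-4-[(2-hydroxy-4,5-dimethoxy-6-methylbenzoyl)oxy]-6-methylbenzoyl}oxy)-6-methylbenzoate
Product: 12 2-hydroxy-4-({2-hydroxy-4-[(2-hydroxy-4,5-dimethoxy-6-methylbenzoyl)oxy]-6-methylbenzoyl}oxy)-6-methylbenzoic acid (CNP0139469.0)
Conditions: H2 (1 atm), 10% Pd/C, EtOAc–THF, rt; dilute aq. HCl wash
Reagents that add atoms: none
Why: Hydrogenolysis of the 4-nitrobenzyl ester, the usual closing move of depside syntheses, should release the carboxylic acid without touching the two aryl ester links or the phenols.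

Compound list
1 | 2,3-dimethoxytoluene | Cc1cccc(OC)c1OC | starting material
2 | 1-bromo-3,4-dimethoxy-2-methylbenzene | COc1ccc(Br)c(C)c1OC | intermediate
3 | (3,4-dimethoxy-2-methylphenyl)lithium | [Li]c1ccc(OC)c(OC)c1C | intermediate (not isolated)
4 | 3,4-dimethoxy-2-methylbenzoic acid | COc1ccc(C(=O)O)c(C)c1OC | intermediate
5 | 4-hydroxy-2-methylbenzoic acid | Cc1cc(O)ccc1C(=O)O | starting material
6 | 4-nitrobenzyl 4-hydroxy-2-methylbenzoate | Cc1cc(O)ccc1C(=O)OCc1ccc([N+](=O)[O-])cc1 | intermediate
7 | 4-nitrobenzyl 4-[(3,4-dimethoxy-2-methylbenzoyl)oxy]-2-methylbenzoate | COc1ccc(C(=O)Oc2cc(C)c(C(=O)OCc3ccc([N+](=O)[O-])cc3)cc2)c(C)c1OC | intermediate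
8 | 4-[(3,4-dimethoxy-2-methylbenzoyl)oxy]-2-methylbenzoic acid | COc1ccc(C(=O)Oc2cc(C)c(C(=O)O)cc2)c(C)c1OC | intermediate
9 | 4-nitrobenzyl 4-({4-[(3,4-dimethoxy-2-methylbenzoyl)oxy]-2-methylbenzoyl}oxy)-2-methylbenzoate (hydroxyl-free tridepside, ring C carboxyl as 4-nitrobenzyl ester) | COc1ccc(C(=O)Oc2cc(C)c(C(=O)Oc3cc(C)c(C(=O)OCc4ccc([N+](=O)[O-])cc4)cc3)cc2)c(C)c1OC | intermediate
10 | tris(trifluoroacetate) of 11 (trifluoroacetoxy on C2 of rings A, B and C) | COc1cc(OC(=O)C(F)(F)F)c(C(=O)Oc2cc(C)c(C(=O)Oc3cc(C)c(C(=O)OCc4ccc([N+](=O)[O-])cc4)c(OC(=O)C(F)(F)F)c3)c(OC(=O)C(F)(F)F)c2)c(C)c1OC | intermediate (not isolated)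
11 | 4-nitrobenzyl 2-hydroxy-4-({2-hydroxy-4-[(2-hydroxy-4,5-dimethoxy-6-methylbenzoyl)oxy]-6-methylbenzoyl}oxy)-6-methylbenzoate | COc1cc(O)c(C(=O)Oc2cc(C)c(C(=O)Oc3cc(C)c(C(=O)OCc4ccc([N+](=O)[O-])cc4)c(O)c3)c(O)c2)c(C)c1OC | intermediate
12 | 2-hydroxy-4-({2-hydroxy-4-[(2-hydroxy-4,5-dimethoxy-6-methylbenzoyl)oxy]-6-methylbenzoyl}oxy)-6-methylbenzoic acid (CNP0139469.0) | COc1cc(O)c(C(=O)Oc2cc(C)c(C(=O)Oc3cc(C)c(C(=O)O)c(O)c3)c(O)c2)c(C)c1OC | target

Total step count: 8
Longest linear sequence: 7 steps (steps 1, 2, 4, 5, 6, 7, 8; step 3 is a one-step branch whose product 6 is used twice)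

Steps most likely to fail

Step 7 (Proposed new method). Three processes may defeat it. Sulfate radical may oxidise the electron-rich ring A or its benzylic methyl without direction. The weakly basic aryl ester carbonyls may fail to deliver the metal, so that the sequence stalls after one or two oxygenations. Hot TFA/TFAA may cause acid-catalysed acyl exchange of the depside links. The fallback uses known chemistry only, sets out from 4 and comes back at 11. The oxygen atoms are brought in at the monomer stage and the depside is then assembled classically. Acid 4 is hydroxylated once by the established carboxylate-directed ortho-C–H hydroxylation of benzoic acids (Pd(OAc)2 cat., KOAc, benzoquinone, O2 1 atm, DMA, 115 °C) to give 6-hydroxy-3,4-dimethoxy-2-methylbenzoic acid F1. Commercial orsellinic acid (Cc1cc(O)cc(O)c1C(=O)O) is alkylated under the conditions of step 3 to give 4-nitrobenzyl 2,4-dihydroxy-6-methylbenzoate F2. Condensation of F1 with F2 by DCC in toluene should acylate only the 4-hydroxyl of F2, because the 2-hydroxyls are tied up in hydrogen bonds to their own carbonyls. This should give 4-nitrobenzyl 2-hydroxy-4-[(2-hydroxy-4,5-dimethoxy-6-methylbenzoyl)oxy]-6-methylbenzoate F3. Hydrogenolysis as in step 5 should free 2-hydroxy-4-[(2-hydroxy-4,5-dimethoxy-6-methylbenzoyl)oxy]-6-methylbenzoic acid F4. A second DCC condensation of F4 with F2 should give 11, which re-enters the route at step 8.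

Step 8. The reduction may stall at the aminobenzyl ester stage, or the liberated arylamine may attack the activated ortho-hydroxy aryl ester links, cleaving depside bonds in the most valuable intermediate. The fallback sets out from 9 and comes back at 12 by reversing the order of deprotection and oxidation. The phenol-free, robust ester 9 is hydrogenolysed as in step 5 to 4-({4-[(3,4-dimethoxy-2-methylbenzoyl)oxy]-2-methylbenzoyl}oxy)-2-methylbenzoic acid F5. The conditions of step 7 are then applied to this free acid, accepting carboxyl direction in place of ester direction on ring C. This should give the tris(trifluoroacetate) of 12 F6, whose carboxyl is reversibly engaged as a mixed anhydride in the medium. The buffered work-up should hydrolyse it to 12 with no step after the oxidation.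

Step 6. Under DMAP catalysis the phenoxide of 6 may attack the aryl ester already present in 8 or 9 and scramble the acyl groups, and slow capture of the carbodiimide adduct may allow rearrangement to an N-acylurea. The fallback sets out from 8 and comes back at 9, replacing base-catalysed carbodiimide coupling with the acid-promoted depside condensation. Acid 8 and phenol 6 are stirred with trifluoroacetic anhydride in toluene at rt. The mixed anhydride of 8 with trifluoroacetic acid F7 forms in the flask and should acylate the phenol of 6. No phenoxide or nucleophilic catalyst is present, so the existing aryl ester should stay intact.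

Further compounds
F1 | step 7 | 6-hydroxy-3,4-dimethoxy-2-methylbenzoic acid | COc1cc(O)c(C(=O)O)c(C)c1OC
F2 | step 7 | 4-nitrobenzyl 2,4-dihydroxy-6-methylbenzoate | Cc1cc(O)cc(O)c1C(=O)OCc1ccc([N+](=O)[O-])cc1
F3 | step 7 | 4-nitrobenzyl 2-hydroxy-4-[(2-hydroxy-4,5-dimethoxy-6-methylbenzoyl)oxy]-6-methylbenzoate | COc1cc(O)c(C(=O)Oc2cc(C)c(C(=O)OCc3ccc([N+](=O)[O-])cc3)c(O)c2)c(C)c1OC
F4 | step 7 | 2-hydroxy-4-[(2-hydroxy-4,5-dimethoxy-6-methylbenzoyl)oxy]-6-methylbenzoic acid | COc1cc(O)c(C(=O)Oc2cc(C)c(C(=O)O)c(O)c2)c(C)c1OC
F5 | step 8 | 4-({4-[(3,4-dimethoxy-2-methylbenzoyl)oxy]-2-methylbenzoyl}oxy)-2-methylbenzoic acid | COc1ccc(C(=O)Oc2cc(C)c(C(=O)Oc3cc(C)c(C(=O)O)cc3)cc2)c(C)c1OC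
F6 | step 8 | tris(trifluoroacetate) of 12 | COc1cc(OC(=O)C(F)(F)F)c(C(=O)Oc2cc(C)c(C(=O)Oc3cc(C)c(C(=O)O)c(OC(=O)C(F)(F)F)c3)c(OC(=O)C(F)(F)F)c2)c(C)c1OC
F7 | step 6 | mixed anhydride of 8 with trifluoroacetic acid | COc1ccc(C(=O)Oc2cc(C)c(C(=O)OC(=O)C(F)(F)F)cc2)c(C)c1OC
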